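**Plan**

1. Retrosynthetic cuts: the C3–OH and the CH2OH on C4 (carbon C23) go back to a 2‑formyl‑2‑methylcyclohexanone in ring A; the C3–C4 bond is then cut by a retro 1,2‑acyl shift, which puts C23 into the ring between C3 and C4 and gives a ring A‑homo 2,3‑epoxy‑3‑methylcycloheptanone; further cuts are C11–O (aryl ether), C9–H/C11–OH (hydroboration), C9=C11 (Wittig), C23=C4 (ring‑closing metathesis), C3–C23 (vinyl Grignard), and C10–C1 and C10–CH3 (two enolate alkylations of (S)‑carvone).
2. Forward order: ring B is the carvone ring from the start; the seven‑membered A‑homo ring is closed onto it by metathesis; ring B is completed (C9 side chain, umbelliferone); epoxidation and ring contraction 7 → 6 then give ring A, and one hydride reduction ends the route.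
3. Enabling feature: in ring A the carbinol C3 and the quaternary C4 (CH3 and CH2OH) form a 1,3‑dioxygenated array, the reduced form of a β‑keto aldehyde; this array is the product of the acyl shift of an α,β‑epoxy ketone, and the isopropenyl group of carvone supplies C4 and its methyl group.
4. Stereochemistry: C5 from (S)‑carvone; C10 by alkylation anti to the isopropenyl group; C9 by hydroboration anti to the C10 methyl group; C4 by α‑face epoxidation followed by inversion in the acyl shift; C3 by axial hydride delivery.

Key step: step 11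

Remark: atom labels follow drimane numbering (decalin C1–C10, C11 = CH2O on C9, C23 = the carbon that ends as CH2OH on C4); β is the face of the C10 methyl group and α the face of C5–H; systematic names in the compound list carry their own locants.

**Step 1**
Reactants: 1 (S)-(+)-carvone
Product: 3 (5S,6R)-2,6-dimethyl-5-(prop-1-en-2-yl)cyclohex-2-en-1-one (trans-6-methylcarvone), via lithium dienolate 2 (not isolated)
Conditions: LiN(iPr)2, THF, −78 °C; then MeI, −78 → 0 °C
Reagents that add atoms: iodomethane CI
Why: Kinetic deprotonation at the α' carbon (C10) gives the cross‑conjugated lithium dienolate, which is C‑methylated (enolate alkylation) mainly anti to the isopropenyl group; the configuration of the new centre does not matter because it is planarised again in step 2.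

**Step 2**
Reactants: 3 trans-6-methylcarvone; 4 2-(2-bromoethyl)-1,3-dioxolane
Product: 6 (5R,6R)-6-[2-(1,3-dioxolan-2-yl)ethyl]-2,6-dimethyl-5-(prop-1-en-2-yl)cyclohex-2-en-1-one, via lithium enolate 5 (not isolated)
Conditions: LiN(iPr)2, THF, −78 → 0 °C; then 4, DMPU, −78 °C → rt
Reagents that add atoms: none
Why: Enolate alkylation of the tetrasubstituted lithium enolate creates the quaternary C10; the electrophile should enter anti to the pseudoaxial isopropenyl group on C5, which places the C1 chain trans and the methyl group cis to it, that is C10–CH3 trans to C5–H.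

**Step 3**
Reactants: 6 dioxolane ketone
Product: 7 3-[(1R,6R)-1,3-dimethyl-2-oxo-6-(prop-1-en-2-yl)cyclohex-3-en-1-yl]propanal
Conditions: 1 M HCl, THF, rt
Reagents that add atoms: water O
Why: Acid‑catalysed acetal hydrolysis should unmask the aldehyde (C3) without touching the enone or the isopropenyl group.

**Step 4**
Reactants: 7 keto aldehyde
Product: 8 (5R,6R)-6-(3-hydroxypent-4-en-1-yl)-2,6-dimethyl-5-(prop-1-en-2-yl)cyclohex-2-en-1-one (both C3 epimers)
Conditions: CH2=CHMgBr, THF, −78 °C; then aq. NH4Cl
Reagents that add atoms: vinylmagnesium bromide C=C[Mg]Br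
Why: Grignard 1,2‑addition should occur at the unhindered aldehyde far faster than at the conjugated ketone flanked by the quaternary C10; the carbinol centre C3 forms without control, which is harmless because it is oxidised to the ketone in step 8.

**Step 5**
Reactants: 8 dienyl carbinol
Product: 9 A-homo enone alcohol (trans-fused; C23=C4 in the seven-membered ring; C3 epimers)
Conditions: second-generation Grubbs catalyst RuCl2(=CHPh)(H2IMes)(PCy3) (5 mol %), CH2Cl2 (0.005 M), 40 °C
Reagents that add atoms: none
Why: Ring‑closing olefin metathesis between the vinyl and isopropenyl groups closes the seven‑membered ring C10–C1–C2–C3–C23–C4–C5 as its trisubstituted cycloalkene with loss of ethene; the trans‑diequatorial arms on C5 and C10 allow closure and the electron‑poor enone alkene of ring B should not compete.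

**Step 6**
Reactants: 9 A-homo enone alcohol
Product: 10 A-homo 7,9(11)-dienol (C9=C11 exocyclic methylene; C3 epimers)
Conditions: Ph3PCH3Br, KOtBu (3 equiv each), toluene, 90 °C
Reagents that add atoms: methyltriphenylphosphonium bromide C[P+](c1ccccc1)(c1ccccc1)c1ccccc1.[Br-]
Why: Wittig methylenation of the ketone, which cannot enolise toward C10, converts C9=O into the exocyclic methylene of a 7,9(11)‑diene; the alkoxide formed from the free hydroxyl is a spectator, hence the excess of ylide.

**Step 7**
Reactants: 10 A-homo dienol
Product: 12 A-homo diol (C9–H α; C11H2OH β; C3 epimers), via bis-boron adduct 11 (not isolated)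
Conditions: 9-BBN (2.5 equiv), THF, 0 °C → rt; then NaOH, H2O2, 0 °C → rt
Reagents that add atoms: hydrogen peroxide OO
Why: Hydroboration–oxidation with bulky 9‑BBN is expected to occur only at the unhindered diene terminus C11 (anti‑Markovnikov) and to deliver hydrogen to C9 from the α face, anti to the axial C10 methyl group, which sets C9; the trisubstituted ring alkenes react much more slowly.

**Step 8**
Reactants: 12 A-homo diol
Product: 13 A-homo enone alcohol with C3=O (3-methylcyclohept-2-enone unit; free C11–OH)
Conditions: MnO2, CH2Cl2, rt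
Reagents that add atoms: none
Why: MnO2 oxidises allylic alcohols selectively, so both C3 epimers should converge on the cycloheptenone while the saturated primary alcohol at C11 is left alone.

**Step 9**
Reactants: 13 A-homo enone alcohol; 14 umbelliferone (7-hydroxy-2H-chromen-2-one)
Product: 15 A-homo enone umbelliferyl ether
Conditions: PPh3, DIAD, THF, 0 °C → rt
Reagents that add atoms: none
Why: Mitsunobu etherification joins the acidic phenol to the primary C11 alcohol under neutral conditions; no stereocentre is involved and the β,β‑disubstituted enone is inert to the reagents.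

**Step 10**
Reactants: 15 A-homo enone umbelliferyl ether
Product: 16 A-homo α-epoxy ketone (oxirane on C23–C4; oxygen on the α face)
Conditions: tBuOOH (decane), DBU, CH2Cl2, rt
Reagents that add atoms: tert-butyl hydroperoxide CC(C)(C)OO
Why: Weitz–Scheffer nucleophilic epoxidation: the peroxide anion should add to C4 of the only reactive enone from the α face, anti to the C10 methyl group and to C6 on C5, and the enolate then closes to the cis‑fused α‑epoxide, which fixes C4 and C23; the ring B alkene and the coumarin are not expected to react.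

**Step 11**
Reactants: 16 A-homo α-epoxy ketone
Product: 17 ring A β-keto aldehyde (C3=O; C4 bearing CH3 β and CHO α)
Conditions: BF3·OEt2, CH2Cl2, 0 °C → rt, short contact time; cold water quench
Reagents that add atoms: none
Why: This is the Lewis‑acid rearrangement of an α,β‑epoxy ketone by 1,2‑acyl shift: BF3 coordinates the oxirane oxygen, the tertiary C4–O bond ionises, and the acyl carbon C3 migrates from C23 to C4 while C23 keeps the oxygen and becomes the formyl group. The closest known reaction is the BF3‑induced ring contraction of isophorone oxide to 2‑formyl‑2,4,4‑trimethylcyclopentanone, here one ring size larger (cycloheptanone to cyclohexanone). Ring A is closed not by a cyclisation but by this 1,2‑shift, which forms the C3–C4 bond through a bridged three‑centre transition state and extrudes C23 from the ring. The only new stereocentre, C4, should arise with inversion at the migration terminus: the acyl carbon bonds to C4 on the face opposite the departing oxygen, so the α‑epoxide gives CH3 β and CHO α, while C5, C9 and C10 are untouched. The step needs acyl migration to win over hydride shift from C23, over proton loss or hydride shift from C5 and over a free cation that would erode stereospecificity; the high migratory aptitude of acyl groups in epoxy ketones, the non‑nucleophilic solvent and the short contact time should secure this, and the non‑basic work‑up protects the non‑enolisable β‑keto aldehyde from deformylation.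

**Step 12**
Reactants: 17 ring A β-keto aldehyde
Product: 18 7-{[(1R,4aS,5S,6R,8aR)-6-hydroxy-5-(hydroxymethyl)-2,5,8a-trimethyl-1,4,4a,5,6,7,8,8a-octahydronaphthalen-1-yl]methoxy}-2H-chromen-2-one (target)
Conditions: NaBH4, EtOH/CH2Cl2, −78 → 0 °C
Reagents that add atoms: none
Why: Hydride should reduce the aldehyde to C23H2OH and the C3 ketone by axial attack on the α face, away from the axial 4β and 10β methyl groups, to give the equatorial 3β alcohol (the usual course for 4,4‑disubstituted 3‑ketones of trans‑decalins); the low temperature and fast aldehyde reduction guard against deformylation, and the coumarin lactone is not expected to be reduced.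

**Compound list**

1 | (S)-(+)-carvone, (5S)-2-methyl-5-(prop-1-en-2-yl)cyclohex-2-en-1-one | CC1=CC[C@H](C(C)=C)CC1=O | starting material
2 | kinetic lithium dienolate of 1 (O–Li on C9; C9=C10 and C7=C8) | CC1=CC[C@H](C(C)=C)C=C1O[Li] | intermediate
3 | (5S,6R)-2,6-dimethyl-5-(prop-1-en-2-yl)cyclohex-2-en-1-one (trans-6-methylcarvone; the minor cis isomer is carried along) | CC1=CC[C@H](C(C)=C)[C@@H](C)C1=O | intermediate
4 | 2-(2-bromoethyl)-1,3-dioxolane | BrCCC1OCCO1 | starting material
5 | lithium enolate of 3 (O–Li on C9; C9=C10 tetrasubstituted) | CC1=CC[C@H](C(C)=C)C(C)=C1O[Li] | intermediate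
6 | (5R,6R)-6-[2-(1,3-dioxolan-2-yl)ethyl]-2,6-dimethyl-5-(prop-1-en-2-yl)cyclohex-2-en-1-one | CC1=CC[C@H](C(C)=C)[C@@](C)(CCC2OCCO2)C1=O | intermediate
7 | 3-[(1R,6R)-1,3-dimethyl-2-oxo-6-(prop-1-en-2-yl)cyclohex-3-en-1-yl]propanal | CC1=CC[C@H](C(C)=C)[C@@](C)(CCC=O)C1=O | intermediate
8 | (5R,6R)-6-(3-hydroxypent-4-en-1-yl)-2,6-dimethyl-5-(prop-1-en-2-yl)cyclohex-2-en-1-one, both carbinol (C3) epimers | CC1=CC[C@H](C(C)=C)[C@@](C)(CCC(O)C=C)C1=O | intermediate
9 | 4-hydroxy-2,7,9-trimethylbicyclo[5.4.0]undeca-2,9-dien-8-one, trans-fused (C5–H α, C10–CH3 β), C3 epimers | CC1=CC[C@@H]2C(C)=CC(O)CC[C@@]2(C)C1=O | intermediate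
10 | 2,7,9-trimethyl-8-methylidenebicyclo[5.4.0]undeca-2,9-dien-4-ol, trans-fused, C3 epimers | CC1=CC[C@@H]2C(C)=CC(O)CC[C@@]2(C)C1=C | intermediate
11 | adduct of 10 with two 9-borabicyclo[3.3.1]nonyl groups (C11–B and C3–O–B), C9–H α | CC1=CC[C@@H]2C(C)=CC(OB3C4CCCC3CCC4)CC[C@@]2(C)[C@@H]1CB1C2CCCC1CCC2 | intermediate
12 | 8-(hydroxymethyl)-2,7,9-trimethylbicyclo[5.4.0]undeca-2,9-dien-4-ol, trans-fused, C9–H α and CH2OH β, C3 epimers | CC1=CC[C@@H]2C(C)=CC(O)CC[C@@]2(C)[C@@H]1CO | intermediate
13 | 8-(hydroxymethyl)-2,7,9-trimethylbicyclo[5.4.0]undeca-2,9-dien-4-one, trans-fused, C9–H α | CC1=CC[C@@H]2C(C)=CC(=O)CC[C@@]2(C)[C@@H]1CO | intermediate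
14 | umbelliferone, 7-hydroxy-2H-chromen-2-one | Oc1ccc2ccc(=O)oc2c1 | starting material
15 | 7-{[2,7,9-trimethyl-4-oxobicyclo[5.4.0]undeca-2,9-dien-8-yl]methoxy}-2H-chromen-2-one, configuration as in 13 | CC1=CC[C@@H]2C(C)=CC(=O)CC[C@@]2(C)[C@@H]1COc1ccc2ccc(=O)oc2c1 | intermediate
16 | 7-{[2,3-epoxy-2,7,9-trimethyl-4-oxobicyclo[5.4.0]undec-9-en-8-yl]methoxy}-2H-chromen-2-one, oxirane oxygen α (syn to C5–H, anti to C10–CH3) | CC1=CC[C@@H]2[C@@]3(C)O[C@H]3C(=O)CC[C@@]2(C)[C@@H]1COc1ccc2ccc(=O)oc2c1 | intermediate
17 | 7-{[5-formyl-2,5,8a-trimethyl-6-oxo-1,4,4a,5,6,7,8,8a-octahydronaphthalen-1-yl]methoxy}-2H-chromen-2-one, trans-decalin, C4: CH3 β and CHO α, other centres as in 18 | CC1=CC[C@@H]2[C@@](C)(C=O)C(=O)CC[C@@]2(C)[C@@H]1COc1ccc2ccc(=O)oc2c1 | intermediate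
18 | 7-{[(1R,4aS,5S,6R,8aR)-6-hydroxy-5-(hydroxymethyl)-2,5,8a-trimethyl-1,4,4a,5,6,7,8,8a-octahydronaphthalen-1-yl]methoxy}-2H-chromen-2-one | CC1=CC[C@@H]2[C@@](C)(CO)[C@H](O)CC[C@@]2(C)[C@@H]1COc1ccc2ccc(=O)oc2c1 | target

**Step count**

Total steps: 12. Longest linear sequence: 12 steps, from (S)-(+)-carvone.

**Steps most likely to fail**

Step 11 (key step). What may go wrong: a hydride shift from C23 or loss of the C5 proton may compete with the acyl shift, a free C4 cation may erode the stereospecificity, and the product may lose its formyl group during work‑up. The fallback sets out from 16 and returns at 17, and moves a siloxy‑bearing carbon instead of an acyl group. Reduction of the ketone (NaBH4, CeCl3, MeOH, −78 °C) gives the epoxy alcohol F1 (either C3 epimer serves). Silylation (TBSOTf, 2,6‑lutidine) gives the epoxy silyl ether F2. The bulky Lewis acid MeAl(OAr)2 (Ar = 4‑bromo‑2,6‑di‑tert‑butylphenyl) in CH2Cl2 at −78 °C should then bring about the known rearrangement of epoxy silyl ethers to β‑siloxy aldehydes: the siloxy‑bearing C3 migrates from C23 to C4 anti to the oxygen and gives the ring‑contracted β‑siloxy aldehyde F3. HF·pyridine frees the β‑hydroxy aldehyde F4, and Dess–Martin oxidation of the C3 carbinol gives 17.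

Step 10. What may go wrong: facial selectivity may be poor, conjugate addition to the β,β‑disubstituted enone may be slow, and the base may deprotonate the γ position C5. The fallback sets out from 15 and returns at 16, and uses a reagent‑controlled, hydroxyl‑directed epoxidation. Corey–Bakshi–Shibata reduction with (R)‑2‑methyl‑CBS‑oxazaborolidine and catecholborane (toluene, −78 °C; alkenyl arm as the large group) should give the 3α allylic alcohol F5. VO(acac)2 with tBuOOH then delivers oxygen syn to the hydroxyl, and only to the allylic alkene, to give the α‑epoxy alcohol F6. Dess–Martin oxidation gives 16.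

Step 2. What may go wrong: alkylation of the hindered enolate by the unactivated bromide may be slow, and elimination of HBr from the bromide or O‑alkylation may compete. The fallback sets out from 3 and returns at 7. The enolate 5 is alkylated with the far more reactive allyl bromide (same anti selectivity expected) to give the 6‑allyl‑6‑methyl ketone F7. Hydroboration of the monosubstituted alkene with disiamylborane and NaBO3 oxidation gives the primary alcohol F8; the isopropenyl group and the hindered ketone should react much more slowly. Dess–Martin oxidation gives aldehyde 7.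

**Further compounds**

F1 | step 11 | A-homo α-epoxy alcohol (C3–OH, either epimer; oxirane on C23–C4, oxygen α) | CC1=CC[C@@H]2[C@@]3(C)O[C@H]3C(O)CC[C@@]2(C)[C@@H]1COc1ccc2ccc(=O)oc2c1
F2 | step 11 | tert-butyldimethylsilyl ether of F1 | CC1=CC[C@@H]2[C@@]3(C)O[C@H]3C(O[Si](C)(C)C(C)(C)C)CC[C@@]2(C)[C@@H]1COc1ccc2ccc(=O)oc2c1
F3 | step 11 | ring A β-siloxy aldehyde (C3–OTBS; C4: CH3 β, CHO α) | CC1=CC[C@@H]2[C@@](C)(C=O)C(O[Si](C)(C)C(C)(C)C)CC[C@@]2(C)[C@@H]1COc1ccc2ccc(=O)oc2c1
F4 | step 11 | ring A β-hydroxy aldehyde (C3–OH; C4: CH3 β, CHO α) | CC1=CC[C@@H]2[C@@](C)(C=O)C(O)CC[C@@]2(C)[C@@H]1COc1ccc2ccc(=O)oc2c1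
F5 | step 10 | A-homo 3α allylic alcohol umbelliferyl ether | CC1=CC[C@@H]2C(C)=C[C@@H](O)CC[C@@]2(C)[C@@H]1COc1ccc2ccc(=O)oc2c1
F6 | step 10 | A-homo α-epoxy 3α-alcohol (hydroxyl and oxirane oxygen cis, both α) | CC1=CC[C@@H]2[C@@]3(C)O[C@H]3[C@@H](O)CC[C@@]2(C)[C@@H]1COc1ccc2ccc(=O)oc2c1
F7 | step 2 | (5R,6R)-configured 6-allyl-2,6-dimethyl-5-(prop-1-en-2-yl)cyclohex-2-en-1-one (allyl trans to isopropenyl) | CC1=CC[C@H](C(C)=C)[C@@](C)(CC=C)C1=O
F8 | step 2 | 6-(3-hydroxypropyl)-2,6-dimethyl-5-(prop-1-en-2-yl)cyclohex-2-en-1-one, configuration as in F7 | CC1=CC[C@H](C(C)=C)[C@@](C)(CCCO)C1=O
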